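**Retrosynthetic overview**
1. Ring A is attached last: the spiro-lactam is converted to its imidoyl triflate and coupled with a 2-pyrrolylboronic acid.
2. Ring B and the spiro N,O-aminal are grown on a δ-lactone carbonyl: addition of a β-metallated β-methoxyacrylate, then NH3 and acid-mediated spiroaminalisation under anomeric control.
3. The 12-membered pyrrolophane is closed at the CH(pyrrolyl)–pyrrole bond by a ferrocene-mediated anodic enolate–pyrrolide coupling.
4. The CH(alkyl) centre comes from a trans-selective Cu-catalysed conjugate addition of a pyrrolylheptyl Grignard to (S)-parasorbic acid, itself made from (S)-propylene oxide.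
5. Ring order: δ-lactone (future tetrahydropyran) → macrocycle → spiro ring B (butenolide, then lactam) → ring A; the ring C pyrrole is bought.

Assumption: the target SMILES is read as spiro C (R), O–CH(CH3) (S), CH(alkyl) (S), CH(pyrrolyl) (S); compounds 1, 2, 7, 8, 16 and 23 are taken as commercial.

**Step 1**
Reactants: 1 (S)-propylene oxide; 2 ethyl propiolate
Product: 4 ethyl (5S)-5-hydroxyhex-2-ynoate, via lithium ethyl propiolate 3 (not isolated)
Conditions: 2, n-BuLi, THF, −78 °C; BF3·OEt2; then 1, −78 °C; aq NH4Cl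
Reagents that add atoms: none
Why: BF3-promoted opening of the epoxide at its CH2 carbon by the lithium acetylide (Yamaguchi–Hirao alkynylation) leaves the bought (S) centre untouched.

**Step 2**
Reactants: 4 ethyl (5S)-5-hydroxyhex-2-ynoate
Product: 6 (S)-parasorbic acid [(6S)-6-methyl-5,6-dihydro-2H-pyran-2-one], via Z-hydroxy enoate 5 (not isolated)
Conditions: H2 (1 atm), Lindlar Pd, quinoline, EtOAc, rt; then TsOH (cat.), PhMe, 50 °C
Reagents that add atoms: none
Why: Lindlar semihydrogenation gives the Z-enoate, whose cis geometry allows acid-catalysed lactonisation; the stereocentre is not involved.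

**Step 3**
Reactants: 7 pyrrole; 8 7-bromoheptanoyl chloride
Product: 10 7-bromo-1-(1H-pyrrol-2-yl)heptan-1-one, via pyrrolylmagnesium bromide 9 (not isolated)
Conditions: 7 (2.2 equiv), EtMgBr, Et2O, 0 °C → rt; then 8, PhMe, −40 → 0 °C; aq NH4Cl
Reagents that add atoms: none
Why: C2-acylation of the ambident pyrrolyl Grignard by an acid chloride (pyrrole Friedel–Crafts-type acylation); the primary bromide is inert at −40 °C.

**Step 4**
Reactants: 10 7-bromo-1-(1H-pyrrol-2-yl)heptan-1-one
Product: 11 2-(7-bromoheptyl)-1H-pyrrole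
Conditions: NaBH4, i-PrOH, reflux
Reagents that add atoms: none
Why: Deoxygenative reduction of a 2-acylpyrrole (carbinol → azafulvene → second hydride addition) gives the 2-alkylpyrrole; a primary alkyl bromide is not reduced by NaBH4 in an alcohol.

**Step 5**
Reactants: 11 2-(7-bromoheptyl)-1H-pyrrole; 6 (S)-parasorbic acid
Product: 13 (4S,6S)-6-methyl-4-[7-(1H-pyrrol-2-yl)heptyl]oxan-2-one, via N,C-dimagnesium reagent 12 (not isolated)
Conditions: 11 (1.3 equiv), i-PrMgCl (1.0 equiv), THF, 0 °C; Mg, LiCl, THF, rt; then CuBr·SMe2 (10 mol %), 6, THF, −78 → −40 °C; aq NH4Cl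
Reagents that add atoms: none
Why: Cu-catalysed conjugate addition of the alkyl Grignard (pyrrole N–H masked as its N–MgCl salt, Normant-type) occurs anti to the C6 methyl of the half-chair lactone, so the 4,6-trans lactone forms and the CH(alkyl) centre (S) is set by the bought centre.

**Step 6**
Reactants: 13 (4S,6S)-6-methyl-4-[7-(1H-pyrrol-2-yl)heptyl]oxan-2-one
Product: 15 macrolactone (3S,4S,6S), via dilithio dianion 14 (not isolated)
Conditions: LiHMDS (2.2 equiv), THF, −78 °C; then Cp2Fe (20 mol %), LiClO4 (0.1 M), THF, 2 mM, RVC(+)/Pt(−), undivided cell, 5 mA, 2.2 F/mol, −40 °C; aq NH4Cl; then DBU (cat.), CH2Cl2, rt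
Reagents that add atoms: none
Why: Proposed new method: anodically generated ferrocenium (about +0.4 V vs SCE) oxidises the lithium lactone enolate of 14 (roughly 0.5 V easier to oxidise than the pyrrolide) to the electrophilic α-lactone radical, which adds to the free α-carbon (C5) of the tethered lithium pyrrolide in a polarity-matched 12-membered ring closure, the adduct radical anion is oxidised and tautomerises to the pyrrole while the cathode evolves H2 from HN(SiMe3)2, and DBU equilibration places the epimerisable C3 centre trans to the C4 chain (S); the closest known reaction type is the stoichiometric Cu(II)- or ferrocenium-mediated oxidative enolate–pyrrole/indole heterocoupling together with ferrocene-mediated anodic radical cyclisation of 1,3-dicarbonyl anions, neither shown on a simple lactone enolate or for a macrocyclisation.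

**Step 7**
Reactants: 15 macrolactone (3S,4S,6S); 16 methyl (E)-3-methoxyacrylate
Product: 19 spiroketal butenolide, via lithiated methoxyacrylate 17 (not isolated), via cerium methoxyacrylate 18 (not isolated)
Conditions: 16 (3.5 equiv), LDA, THF, −95 °C; CeCl3, −78 °C; then 15, −78 → 0 °C; aq NH4Cl; CSA (cat.), CH2Cl2, rt
Reagents that add atoms: none
Why: The chelated β-lithio-β-methoxyacrylate (a β-acylvinyl anion), made less basic as its organocerium so that addition beats enolisation of the acidic α-pyrrolyl C–H, adds once to the lactone carbonyl and the lactol oxygen then lactonises onto the cis ester (tetronate formation); existing centres are untouched and the new spiro centre is re-set in step 8.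

**Step 8**
Reactants: 19 spiroketal butenolide
Product: 21 spiro-lactam, via 5-hydroxy-lactam 20 (not isolated)
Conditions: NH3 (7 M in MeOH), rt; concentrate; TFA (cat.), CH2Cl2, 4 Å MS, rt
Reagents that add atoms: ammonia, N
Why: Ammonolysis of the ketal-type butenolide gives the 5-hydroxy-lactam, and acid ionises it to an N-acyliminium ion that the secondary hydroxyl captures in a reversible six-ring closure (N-acyliminium spirocyclisation), so the spiro centre settles as the anomerically stabilised epimer with C–N axial (R).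

**Step 9**
Reactants: 21 spiro-lactam
Product: 22 imidoyl triflate
Conditions: Tf2O (1.2 equiv), 2,6-di-tert-butyl-4-methylpyridine, CH2Cl2, −78 → 0 °C; aq NaHCO3
Reagents that add atoms: triflic anhydride, O=S(=O)(OS(=O)(=O)C(F)(F)F)C(F)(F)F
Why: O-sulfonylation of the secondary lactam gives the imidoyl triflate, the standard activation of 4-methoxy-pyrrolin-2-ones for bipyrrole synthesis; it is faster at −78 °C than attack on the dialkylpyrrole and touches no stereocentre.

**Step 10**
Reactants: 22 imidoyl triflate; 23 N-Boc-pyrrole-2-boronic acid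
Product: 25 premarineosin A, via N-Boc-premarineosin A 24 (not isolated)
Conditions: Pd(PPh3)4 (10 mol %), K2CO3, 1,4-dioxane/H2O, 90 °C
Reagents that add atoms: none
Why: Suzuki–Miyaura coupling of the imidoyl triflate installs ring A, and the N-Boc group on the resulting 2-iminylpyrrole is cleaved by hot aqueous carbonate in the same pot; no stereocentre is affected.

**Compound list**
1 | (S)-propylene oxide [(2S)-2-methyloxirane] | C[C@H]1CO1 | starting material
2 | ethyl propiolate | CCOC(=O)C#C | starting material
3 | lithium ethyl propiolate | [Li]C#CC(=O)OCC | intermediate (not isolated)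
4 | ethyl (5S)-5-hydroxyhex-2-ynoate | CCOC(=O)C#CC[C@H](C)O | intermediate
5 | ethyl (2Z,5S)-5-hydroxyhex-2-enoate | CCOC(=O)/C=C\C[C@H](C)O | intermediate (not isolated)
6 | (S)-parasorbic acid [(6S)-6-methyl-5,6-dihydro-2H-pyran-2-one] | C[C@H]1CC=CC(=O)O1 | intermediate
7 | pyrrole | c1cc[nH]c1 | starting material
8 | 7-bromoheptanoyl chloride | O=C(Cl)CCCCCCBr | starting material
9 | pyrrol-1-ylmagnesium bromide | Br[Mg]n1cccc1 | intermediate (not isolated)
10 | 7-bromo-1-(1H-pyrrol-2-yl)heptan-1-one | O=C(CCCCCCBr)c1ccc[nH]1 | intermediate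
11 | 2-(7-bromoheptyl)-1H-pyrrole | BrCCCCCCCc1ccc[nH]1 | intermediate
12 | N,C-dimagnesium reagent: 1-(chloromagnesio)-2-[7-(bromomagnesio)heptyl]pyrrole | Cl[Mg]n1cccc1CCCCCCC[Mg]Br | intermediate (not isolated)
13 | (4S,6S)-6-methyl-4-[7-(1H-pyrrol-2-yl)heptyl]oxan-2-one (4,6-trans) | C[C@H]1C[C@H](CCCCCCCc2ccc[nH]2)CC(=O)O1 | intermediate
14 | dilithio dianion of 13 (lithium lactone enolate, N-lithiopyrrolide) | C[C@H]1C[C@H](CCCCCCCc2cccn2[Li])C=C(O[Li])O1 | intermediate (not isolated)
15 | macrolactone (3S,4S,6S): 6-methyloxan-2-one whose C3 is bonded to pyrrole C5 and whose C4 is joined through (CH2)7 to pyrrole C2 (12-membered 2,5-pyrrolophane; H-3/H-4 trans; C4 chain/C6 methyl trans) | O=C1O[C@@H](C)C[C@@H]2CCCCCCCc3ccc([nH]3)[C@@H]12 | intermediate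
16 | methyl (E)-3-methoxyacrylate | CO/C=C/C(=O)OC | starting material
17 | methyl (Z)-3-lithio-3-methoxyacrylate | CO/C([Li])=C/C(=O)OC | intermediate (not isolated)
18 | methyl (Z)-3-(dichlorocerio)-3-methoxyacrylate | CO/C([Ce](Cl)Cl)=C/C(=O)OC | intermediate (not isolated)
19 | spiroketal butenolide: 4-methoxyfuran-2(5H)-one whose C5 is the former lactone carbon of 15, spiro to the oxane (drawn as the anomeric epimer; centre re-set in step 8) | COC1=CC(=O)O[C@]12O[C@@H](C)C[C@@H]1CCCCCCCc3ccc([nH]3)[C@H]12 | intermediate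
20 | 5-hydroxy-lactam: 5-hydroxy-4-methoxy-1,5-dihydro-2H-pyrrol-2-one bearing at C5 the macrocyclic CH(pyrrolyl) carbon; side chain CH2CH(OH)CH3 free; hemiaminal centre undefined | COC1=CC(=O)NC1(O)[C@@H]1c2ccc(CCCCCCC[C@H]1C[C@H](C)O)[nH]2 | intermediate (not isolated)
21 | spiro-lactam: 4-methoxy-1,5-dihydro-2H-pyrrol-2-one whose C5 is the (R) spiro carbon of the oxane; other centres as in the target | COC1=CC(=O)N[C@]12O[C@@H](C)C[C@@H]1CCCCCCCc3ccc([nH]3)[C@H]12 | intermediate
22 | imidoyl triflate of 21 (3-methoxy-2H-pyrrol-5-yl triflate, spiro at C2) | COC1=CC(OS(=O)(=O)C(F)(F)F)=N[C@]12O[C@@H](C)C[C@@H]1CCCCCCCc3ccc([nH]3)[C@H]12 | intermediate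
23 | N-Boc-pyrrole-2-boronic acid | CC(C)(C)OC(=O)n1cccc1B(O)O | starting material
24 | N-Boc-premarineosin A (Boc on ring A nitrogen) | COC1=CC(c2cccn2C(=O)OC(C)(C)C)=N[C@]12O[C@@H](C)C[C@@H]1CCCCCCCc3ccc([nH]3)[C@H]12 | intermediate (not isolated)
25 | premarineosin A | COC1=CC(c2ccc[nH]2)=N[C@]12O[C@@H](C)C[C@@H]1CCCCCCCc3ccc([nH]3)[C@H]12 | target

**Step count and risks**
Total steps: 10. Longest linear sequence: 8 (steps 1, 2, 5, 6, 7, 8, 9, 10 from (S)-propylene oxide); steps 3 and 4 are a two-step side branch.

Most likely to fail, step 6 (the proposed new anodic macrocyclisation). The product enolate is more acidic and about as oxidisable as the starting enolate, so over-oxidation, oligomerisation or attack at a pyrrole β-carbon can compete; the trans preference at C3 within the macrocycle is expected but not proven. The fallback uses known chemistry, sets out from 6 (with 7 for the pyrrole piece) and comes back at 15. Cu-catalysed conjugate addition of hex-5-enylmagnesium bromide to 6 gives (4S,6S)-4-(hex-5-en-1-yl)-6-methyloxan-2-one F1. Pyrrole 7 is allylated through its Grignard salt with allyl bromide to 2-(prop-2-en-1-yl)-1H-pyrrole F2. The lithium enolate of F1 and N-lithiated F2 (3 equiv) are joined by the established copper(II) 2-ethylhexanoate oxidative enolate–pyrrole heterocoupling to (3S,4S,6S)-4-(hex-5-en-1-yl)-6-methyl-3-[5-(prop-2-en-1-yl)-1H-pyrrol-2-yl]oxan-2-one F3. Ring-closing metathesis (Grubbs II, CH2Cl2, 1 mM, 40 °C) gives the unsaturated macrolactone F4, and H2 over Pd/C gives 15.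

Second, step 7 (organocerium addition to the α-pyrrolyl lactone). Enolisation of the acidic C3–H or consumption of the reagent by the pyrrole N–H may stop the addition. The fallback sets out from 15 and comes back at 19. AlMe3 and MeNH(OMe)·HCl open the lactone to the hydroxy Weinreb amide F5, whose α-C–H is several pK units less acidic. TESCl and imidazole give the triethylsilyl ether F6. Excess 17 adds once to the Weinreb amide to give the keto ester F7. HF·pyridine followed by CSA removes the silyl group and closes the lactol and the butenolide to 19.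

Third, step 5 (Grignard formation and conjugate addition with a free pyrrole N–H). Incomplete magnesium insertion or self-alkylation of the magnesium pyrrolide can erode the yield. The fallback sets out from 6 and comes back at 13. Cu-catalysed addition of hept-6-enylmagnesium bromide to 6 gives (4S,6S)-4-(hept-6-en-1-yl)-6-methyloxan-2-one F8. Hydroboration with 9-BBN gives the B-alkyl-9-BBN adduct F9. In the same pot, B-alkyl Suzuki coupling (Pd(dppf)Cl2, K3PO4) with tert-butyl 2-bromopyrrole-1-carboxylate gives the N-Boc lactone F10. Thermolysis at 180 °C removes the Boc group to give 13.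

**Further compounds**
F1 | step 6 | (4S,6S)-4-(hex-5-en-1-yl)-6-methyloxan-2-one | C[C@H]1C[C@H](CCCCC=C)CC(=O)O1
F2 | step 6 | 2-(prop-2-en-1-yl)-1H-pyrrole | C=CCc1ccc[nH]1
F3 | step 6 | (3S,4S,6S)-4-(hex-5-en-1-yl)-6-methyl-3-[5-(prop-2-en-1-yl)-1H-pyrrol-2-yl]oxan-2-one | O=C1O[C@@H](C)C[C@H](CCCCC=C)[C@H]1c2ccc(CC=C)[nH]2
F4 | step 6 | unsaturated macrolactone (15 with a C=C in the bridge, E/Z mixture) | O=C1O[C@@H](C)C[C@@H]2CCCCC=CCc3ccc([nH]3)[C@@H]12
F5 | step 7 | hydroxy Weinreb amide from ring-opening of 15 | CON(C)C(=O)[C@@H]1c2ccc(CCCCCCC[C@H]1C[C@H](C)O)[nH]2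
F6 | step 7 | triethylsilyl ether of F5 | CON(C)C(=O)[C@@H]1c2ccc(CCCCCCC[C@H]1C[C@H](C)O[Si](CC)(CC)CC)[nH]2
F7 | step 7 | keto ester: methyl (Z)-3-methoxy-4-oxobut-2-enoate acylated at C4 by the macrocyclic CH(pyrrolyl) carbon, OTES side chain | COC(=O)/C=C(/OC)C(=O)[C@@H]1c2ccc(CCCCCCC[C@H]1C[C@H](C)O[Si](CC)(CC)CC)[nH]2
F8 | step 5 | (4S,6S)-4-(hept-6-en-1-yl)-6-methyloxan-2-one | C[C@H]1C[C@H](CCCCCC=C)CC(=O)O1
F9 | step 5 | B-alkyl-9-BBN adduct of F8 | C[C@H]1C[C@H](CCCCCCCB2C3CCCC2CCC3)CC(=O)O1
F10 | step 5 | N-Boc derivative of 13 | C[C@H]1C[C@H](CCCCCCCc2cccn2C(=O)OC(C)(C)C)CC(=O)O1
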